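The numbers in the tables come from a simulation on assumed constants; noise was put on by code.

The beta run charged more substrate than coupling partner, and its target, crystals included, stands at 63.6 % at 4.00 h. The delta run had the excess the other way and reaches 96.9 % at 4.00 h. Two chemists argue over a flask with equal charges.

| flask | substrate | coupling partner | remark | time |
|---|---|---|---|---|
| delta | 0.17 M | 0.26 M | run made earlier |  |
| beta | 0.39 M | 0.26 M | run made earlier |  |
| flask | 0.26 M | 0.260 M |  | 6.0 h |

| run | time / h | target / % | crystals / % |
|---|---|---|---|
| delta | 0.250 | 42.2 | 4.6 |
| delta | 0.667 | 71.1 | 13.6 |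
| delta | 1.33 | 90.0 | 33.6 |
| delta | 2.00 | 93.7 | 52.7 |
| delta | 3.00 | 95.6 | 67.2 |
| delta | 4.00 | 96.9 | 76.7 |
| beta | 0.667 | 60.3 | 10.7 |
| beta | 1.33 | 64.5 | 28.1 |
| beta | 2.00 | 64.8 | 38.9 |
| beta | 2.50 | 66.1 | 44.9 |
| beta | 3.00 | 64.7 | 48.2 |
| beta | 4.00 | 63.6 | 53.9 |

(each reading ± 1 percentage point)

- what is said of target includes crystals
- crystals is a solid; its amount is given per volume of the solution

* amount of target and crystals together at 6.0 h, in percent of the substrate charged
* concentration of target in solution at 6.0 h, in percent of saturation

The second chemist writes the balance of the smaller charge, the limiting reagent. If one substrate and one coupling partner make one target, target cannot pass the smaller charge divided by the substrate charge. She calls this the ceiling, and for the new flask it is 100 %. The beta run's ceiling is 66.7 % and the delta run's 100 %, so in her view both runs were nearing the end of a reagent. The delta run's last reading lies 3.1 percentage points under its ceiling. The new flask has no excess of coupling partner, so both reagents thin together, and she allows twice that gap. This reckoning of her own gives 93.8 %. The ceiling says nothing about saturation, so she offers no figure for it.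

The first chemist reads the beta run's stall as lost rate, and his second-order fits have a constant that runs high “early, then falling”. His forecast differs from her figure: 86 % for the yield, with dissolved target at 143 % of saturation.

The flask gives 93.2 %, with dissolved target at 637 % of saturation.

    crystals ⇌ target, rate k1*(cs1 - [target]) while solid is left; crystals form when [target] > cs1 (solubility = 2.80 mM, k = 1.50 × 10⁻⁴ s⁻¹)
    substrate + coupling partner → target, rate k2*[substrate]*[coupling partner]^0.5 (k = 0.00130 L⁰·⁵ mol⁻⁰·⁵ s⁻¹)
    target ⇌ isomer of the product (K = 1.10, k = 1.00 × 10⁻⁵ s⁻¹)

The forecast's 86 % lies near what this flask holds earlier: target and crystals stand at 84.7 % at 1.50 h. At 6.0 h the flask lies 6.8 points under its ceiling, and that gap is held by 5.28 % of isomer of the product and 1.50 % of substrate. With 0.65 M of substrate and the same coupling partner, the ceiling drops to 40.0 %, and that neighbouring flask gives 37.8 %, its coupling partner down to 0 %.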